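If I want to know where this flask stops, I count turnovers rather than hours: one turnover is a fall of the electrophile by a factor e, so the turnovers done are the natural logarithm of charged over left.

the same everywhere: electrophile 20 mM

| flask | nucleophile | remark | time |
|---|---|---|---|
| epsilon | 1.7 equiv | run made earlier |  |
| alpha | 2.5 equiv | run made earlier |  |
| birch | 1.20 equiv |  | 8.0 h |
| maple | 1.60 equiv |  | 8.0 h |

| run | time / h | electrophile / % | target / % |
|---|---|---|---|
| epsilon | 0.417 | 52 | 48 |
| epsilon | 0.833 | 36 | 59 |
| epsilon | 1.50 | 33 | 58 |
| epsilon | 3.00 | 30 | 60 |
| epsilon | 6.00 | 29 | 50 |
| alpha | 0.500 | 33 | 65 |
| alpha | 1.33 | 18 | 75 |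
| alpha | 2.50 | 12 | 74 |
| alpha | 4.00 | 13 | 71 |
| alpha | 6.00 | 16 | 61 |

(standard deviation of a reading: 2 percentage points)

- part of the electrophile that has reacted at the end, birch
- part of the electrophile that has reacted at the end, maple
- what raising the equivalents of nucleophile from its lowest to its highest value here does to the part of the electrophile that has reacted (changes below 5 percentage points count as none) (no change / it falls / it rises)

The first setting is time. By hand, more hours should consume more electrophile while nominal nucleophile stands. In the epsilon run, however, the electrophile only drifts from 33% at 1.50 h to 29% at 6.00 h, a change of twice the scatter, so I expect little from the longer time.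

The second setting is the charge. By hand, 1.20 equiv should finish the electrophile, yet the mean of the last 3 readings leaves 30.7% in epsilon with 1.7 equiv and 13.7% in alpha with 2.5 equiv. So I write a balance for the nucleophile: the equivalents charged equal the part reacted plus a side cost for each turnover. Epsilon gives 0.852 and alpha 0.822. I take their mean, 0.837, as the side cost per turnover, the equivalents lost elsewhere while the electrophile falls by a factor e, and I hold the electrophile at 20 mM, as in both runs.

Solving the balance, I reckon 54.5% for birch and 67.2% for maple. The forecast stands slightly higher, at 56% and 69%, and its trend is that it rises, on this ground: “Nucleophile dying in a first-order side path fits well.”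

The flask gives 54.3% for birch and 67.5% for maple, and it rises, by 13 percentage points.

    electrophile + nucleophile → acid set free + target (k = 107 M⁻¹ h⁻¹)
    nucleophile + acid set free ⇌ protonated nucleophile, settled at all times (K = 68300 M⁻¹)
    nucleophile ⇌ dormant form (K = 16.0, k = 0.304 h⁻¹)
    2 nucleophile → homo dimer (k = 14.9 M⁻¹ h⁻¹)
    target ⇌ isomer of the product (K = 22.0, k = 0.0616 h⁻¹)

At the side cost per turnover, the part reacted that the flask gives for maple asks for 1.62 against the 1.60 equiv charged. At the end of maple the nucleophile, the limiting reagent, has 0.33% of its charge still there unbound, less than the 32% of the charged electrophile still there. At that moment in maple the half-life of the electrophile by the making of target is 61 h, long against the 8.0 h of the run. For a flask like maple with 0.640 equiv, the same balance gives 31.9% of the electrophile reacted, and in that flask 32.3% has reacted at the end.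

The readings come from a simulation with constants of no real substance; the scatter is artificial.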